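## The problem

Compound 18 is a 1-aryl-1,2-dihydronaphthalene in which ring B (C1 guaiacyl-bearing, C2 CH2OAc-bearing, C3 CHO-bearing, C4, fusion carbons C4a and C8a) is fused to the 6-methoxy-7-hydroxy arene ring A; these locants are used for every compound below. Only two stereocentres remain, C1 (S) and C2 (R), vicinal and trans; neither hydrogen is acidified by the carbonyl group, so they cannot be corrected by equilibration and must be created together, in the right relative and absolute sense, when ring B is formed. C2 carries a one-carbon alcohol (as its acetate) and C3 a one-carbon aldehyde, and the two must be told apart from the outset, because the acetate survives neither hydride reagents nor alkoxide. The dihydronaphthalene is one dehydrogenation away from an achiral 1-arylnaphthalene, and the enal and the styrene-type alkene rule out catalytic hydrogenation late in the route. The two electron-rich phenols have to stay masked through every organometallic, photochemical and oxidative step. The enabling feature is that ring A is ortho-disubstituted by C1 and C4, while the bonds C1–C2 and C3–C4 flank the two-carbon unit C2–C3 that carries both oxygenated substituents, so ring A with C1 and C4 is an o-quinodimethane and C2–C3 a dienophile. If C4 enters as an aldehyde carbon, that quinodimethane is the photoenol of a 2-benzylbenzaldehyde, and the hydroxyl it leaves on C4 is the leaving group needed to draw the C3=C4 bond.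

## Retrosynthesis

**18 from 17 (O–benzyl bonds).** The phenols are released last from bis(benzyl ether) 17. Benzyl ethers are inert to every earlier step, which speaks for them against silyl or acyl masking. Hydrogenolysis is excluded by the alkene and the enal, so the forward step has to be a non-reductive Lewis-acid debenzylation that leaves the acetate, the enal and the methyl ethers alone.

**17 from 16 and 15 (acetyl–O, then Si–O).** The acetate cannot pass through a hydride reduction, so the C2 oxygen travels as a tert-butyldimethylsilyl ether (15) and is exchanged for acetate via alcohol 16 only after the aldehyde exists. This costs two steps; carrying the acetate from the start would save them but would not survive the conversion of ester into aldehyde.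

**15 from 14 and 13 (oxidation level at the C3 carbon).** Enal 15 comes from allylic alcohol 14 by selective allylic oxidation, and 14 from conjugated methyl ester 13 by 1,2-reduction. The ester is kept up to this point because it is the carbonyl that binds the template in the ring-forming step.

**13 from 11 (C3=C4).** The alkene is drawn by dehydration of β-hydroxy ester 11 through its sulfonate 12. The C4 hydroxyl is the residue of the photoenol and C3–H is α to the ester, so the elimination can go only one way. C3 and C4 are sacrificed here, so of the four stereocentres of 11 only C1 and C2 have to be right.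

**11 from 6 and 9 (C1–C2 and C3–C4).** This is the strategic cut. Against a C1–C8a Friedel–Crafts closure it does not pass C1 through a cation, and against a C2–C3 closure it does not need C1 to be set in an earlier operation. Both fragments are flat and simple: diarylmethane aldehyde 6 holds both aryl rings, C1 and C4, and (E)-enoate 9 holds C2, C3 and both one-carbon substituents. The forward reaction, running through the transient dienol 10, must deliver regiochemistry (ester next to the carbinol), endo topology (which fixes C1/C2 trans) and one enantiomer.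

**6 from 2 and 5 (aryl–CH2 bond).** The diarylmethane is cut at the C(sp2)–C(sp3) bond into bromoaldehyde 2 and benzylic boronate 5, joined by Suzuki–Miyaura coupling with the aldehyde unprotected. The classical alternative, addition of a lithiated acetal of 2 to an aryl aldehyde followed by deoxygenation of the diaryl carbinol, is longer. Its deoxygenation is also awkward: acid lets the carbinol close onto the acetal to a phthalan, and hydrogenolysis would remove the benzyl ethers.

**Fragments.** Boronate 5 comes from chloride 4 and this from alcohol 3. Bromide 2 comes from 6-bromovanillin 1, whose substitution pattern (oxygen para and methoxy meta to the formyl group, bromine at the future C8a) is exactly that of ring A. Enoate 9 comes from aldehyde 7 and ylide 8 by Wittig olefination.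

## Roads not taken

Alternative 1: gold-catalysed enyne cycloisomerisation.
- *Cut:* C2–C3 and C1–C8a, leading back to aryl propargyl (E)-cinnamyl ether A2.
- *Forward step:* the cationic chiral digold complex DTBM-SEGPHOS(AuCl)2/AgSbF6 (ligand enantiomer as required for A1) activates the alkyne; the alkene attacks, and the resulting cyclopropyl gold carbene is opened by ring A. This gives tetrahydronaphthofuran A1 with ring B and the tetrahydrofuran closed at once.
- *Merits:* A2 is available in about three steps. The trans C1/C2 relation follows stereospecifically from the (E)-alkene. The chiral source is catalytic, which the chosen plan (stoichiometric Ti(OiPr)4 and diol) cannot match. In steps to the carbocyclic core this road is better.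
- *Weak points:* in A1 the C2 and C3 one-carbon units are locked in one cyclic ether at the same oxidation level. Reaching 18 needs a selective allylic C–H oxidation of one ether CH2 on a substrate whose C1–H is doubly benzylic and whose ring B aromatises readily under such oxidants. The resulting lactol must then be opened and acetylated on one side only.
- *Comparison:* the chosen plan is longer to the core but brings C2 and C3 in already differentiated (silyl ether and ester) and needs no C–H oxidation on the dihydronaphthalene.

Alternative 2: cyclopropyl ketone opening and Friedel–Crafts closure.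
- *Cut:* C1–C8a, leading back to aryl cyclopropyl ketone A4.
- *Forward step:* SnCl4 opens the donor–acceptor bond of A4 at the aryl-bearing carbon, and ring A (para to its methoxy group) captures the benzylic cation to give tetralone A3.
- *Merits:* the only stereocentre that must be made beforehand is the acetoxymethyl-bearing carbon, by asymmetric cyclopropanation, a better-established source of absolute configuration than a templated photoreaction. The acetate is in place early.
- *Weak points:* A3 lacks the C3 formyl carbon. Introducing it by enolate formylation needs base that the acetate does not tolerate. The C4 ketone must then be removed with transposition to the C3=C4 enal, about five further operations plus a protecting-group exchange. C1 passes through a cation, so its configuration rests on 1,2-induction from C2.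
- *Comparison:* the chosen plan delivers every skeletal carbon, including the C3 carbonyl carbon, in the ring-forming step and leaves C4 with the leaving group already attached.

Alternative 3: intramolecular allylic alkylation with vinyl as latent hydroxymethyl.
- *Cut:* C2–C3, leading back to β-keto ester allylic carbonate A6.
- *Forward step:* Pd(PPh3)4 ionises the carbonate and the β-keto ester carbon attacks the near allyl terminus, closing ring B as vinyl tetralone A5.
- *Merits:* the cyclisation is a mild, predictable six-membered ring closure, more certain than a photochemical cycloaddition. It shares with the chosen plan a C3 ester and a C4 oxygen for later elimination.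
- *Weak points:* the C1 diarylmethine stereocentre must be made enantioselectively before the key step. It then sits next to the allylpalladium terminus, where β-hydride elimination to a 1,1-diaryldiene can destroy it. C2 is set only by 1,2-induction. The vinyl group must be degraded by one carbon to CH2OAc before the C3=C4 alkene is introduced, giving the longest end-game of the four.
- *Comparison:* the chosen plan creates C1 and C2 in one event with their relation fixed by alkene and dienol geometry, and brings the C2 substituent in with the right carbon count.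

Key step: step 6

Assumption: one enantiomer of the TADDOL-derived titanium template is taken to leave open the dienolate face that leads to (1S,2R,3S,4S)-11; the sense of induction is to be established on the first run.

## Route

Step 1
Reactants: 1 6-bromovanillin (2-bromo-4-hydroxy-5-methoxybenzaldehyde)
Product: 2 4-(benzyloxy)-2-bromo-5-methoxybenzaldehyde
Conditions: BnBr, K2CO3, DMF, rt
Reagents that add atoms: benzyl bromide, BrCc1ccccc1
Why: Williamson O-alkylation of the phenoxide; the aldehyde and aryl bromide are inert to carbonate in DMF.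

Step 2
Reactants: 3 [4-(benzyloxy)-3-methoxyphenyl]methanol
Product: 4 1-(benzyloxy)-4-(chloromethyl)-2-methoxybenzene
Conditions: SOCl2, CH2Cl2, 0 °C to rt
Reagents that add atoms: thionyl chloride, ClS(Cl)=O
Why: Chlorodehydroxylation through the chlorosulfite; the p-alkoxybenzyl system ionises easily, so the exchange should run cold and the chloride is used without storage.

Step 3
Reactants: 4 1-(benzyloxy)-4-(chloromethyl)-2-methoxybenzene
Product: 5 2-[4-(benzyloxy)-3-methoxybenzyl]-4,4,5,5-tetramethyl-1,3,2-dioxaborolane
Conditions: B2pin2, Pd(dba)2 (cat.), P(4-MeOC6H4)3, KOAc, PhMe, 50 °C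
Reagents that add atoms: bis(pinacolato)diboron, CC1(C)OB(OC1(C)C)B1OC(C)(C)C(C)(C)O1
Why: Miyaura borylation of a benzylic chloride (oxidative addition to zerovalent palladium, acetate-assisted transmetalation with the diboron, reductive elimination); the weak base KOAc keeps the product from coupling with unreacted chloride.

Step 4
Reactants: 2 4-(benzyloxy)-2-bromo-5-methoxybenzaldehyde; 5 2-[4-(benzyloxy)-3-methoxybenzyl]-4,4,5,5-tetramethyl-1,3,2-dioxaborolane
Product: 6 4-(benzyloxy)-2-[4-(benzyloxy)-3-methoxybenzyl]-5-methoxybenzaldehyde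
Conditions: Pd(OAc)2 (cat.), 2-dicyclohexylphosphino-2′,6′-dimethoxybiphenyl (SPhos), K3PO4, PhMe/H2O, 80 °C
Reagents that add atoms: none
Why: Suzuki–Miyaura C(sp2)–C(sp3) coupling; the ortho-formyl group speeds oxidative addition, the benzylpalladium intermediate has no β-hydrogen, and the free aldehyde tolerates phosphate base.

Step 5
Reactants: 7 (tert-butyldimethylsilyloxy)acetaldehyde; 8 methyl (triphenylphosphoranylidene)acetate
Product: 9 methyl (E)-4-[(tert-butyldimethylsilyl)oxy]but-2-enoate
Conditions: CH2Cl2, rt
Reagents that add atoms: none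
Why: Wittig olefination with a stabilised ylide, which should give the (E)-enoate needed to fix the C2/C3 trans relation in step 6.

Step 6
Reactants: 6 4-(benzyloxy)-2-[4-(benzyloxy)-3-methoxybenzyl]-5-methoxybenzaldehyde; 9 methyl (E)-4-[(tert-butyldimethylsilyl)oxy]but-2-enoate
Product: 11 methyl (1S,2R,3S,4S)-7-(benzyloxy)-1-[4-(benzyloxy)-3-methoxyphenyl]-2-{[(tert-butyldimethylsilyl)oxy]methyl}-4-hydroxy-6-methoxy-1,2,3,4-tetrahydronaphthalene-3-carboxylate, via (E,E)-hydroxy-o-quinodimethane 10 (not isolated)
Conditions: Ti(OiPr)4 (stoichiometric), trans-2,2-dimethyl-α,α,α′,α′-tetraphenyl-1,3-dioxolane-4,5-dimethanol (TADDOL, used as whichever enantiomer delivers (1S,2R,3S,4S)-11), PhMe, hν (365 nm), rt, Ar; then aq. NaHCO3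
Reagents that add atoms: none
Why: Excitation of the aldehyde of 6 (n,π*) and 1,5-hydrogen transfer from the doubly benzylic CH2 give a biradical that relaxes to the dienols; the (Z)-dienol returns to 6 by a 1,5-shift, while the (E,E)-dienol 10, with hydroxyl and aryl both pointing outward, lives long enough to exchange onto titanium as a dienolate. The ester carbonyl of 9 binds the same titanium centre, so the cycloaddition is a templated suprafacial [4+2] Diels–Alder reaction, the known photoenolisation/Diels–Alder reaction of 2-alkylbenzaldehydes in its Ti(OiPr)4-mediated enantioselective form. Ring B is closed by this intermolecular cycloaddition as a six-membered carbocycle annulated to ring A, whose aromaticity returns in the same event and supplies the driving force. Regiochemistry follows both the template and the polarity of the dienol: the nucleophilic remote terminus C1 bonds to the β-carbon of the enoate, and the ester carbon ends on C3 next to the carbinol C4. The C1/C4 cis relation comes from the E,E geometry of 10, the C2/C3 trans relation from the (E)-alkene of 9, and the C3/C4 cis relation, and through it C1/C2 trans, from the endo arrangement enforced by the O–Ti–O=C bridge. The absolute configuration of all four centres is decided by which face of the titanium-bound dienolate the chiral diolate leaves open. The step needs regio-, endo- and face selectivity together with selective excitation of 6; the first two are secured by the template and the fixed alkene geometries, the last by irradiating at 365 nm, where only the aryl aldehyde absorbs.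

Step 7
Reactants: 11 methyl (1S,2R,3S,4S)-7-(benzyloxy)-1-[4-(benzyloxy)-3-methoxyphenyl]-2-{[(tert-butyldimethylsilyl)oxy]methyl}-4-hydroxy-6-methoxy-1,2,3,4-tetrahydronaphthalene-3-carboxylate
Product: 13 methyl (1S,2R)-7-(benzyloxy)-1-[4-(benzyloxy)-3-methoxyphenyl]-2-{[(tert-butyldimethylsilyl)oxy]methyl}-6-methoxy-1,2-dihydronaphthalene-3-carboxylate, via C4 methanesulfonate 12 (not isolated)
Conditions: MsCl, Et3N, CH2Cl2, 0 °C; then DBU, rt
Reagents that add atoms: none
Why: Sulfonylation of the benzylic alcohol followed by E2/E1cB elimination; in the 3,4-cis adduct C3–H is anti to the C4 leaving group and α to the ester, so only the C3=C4 alkene, conjugated with ring A and the ester, can form. C1–H and C2–H are not activated, so both stereocentres are untouched.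

Step 8
Reactants: 13 methyl (1S,2R)-7-(benzyloxy)-1-[4-(benzyloxy)-3-methoxyphenyl]-2-{[(tert-butyldimethylsilyl)oxy]methyl}-6-methoxy-1,2-dihydronaphthalene-3-carboxylate
Product: 14 [(1S,2R)-7-(benzyloxy)-1-[4-(benzyloxy)-3-methoxyphenyl]-2-{[(tert-butyldimethylsilyl)oxy]methyl}-6-methoxy-1,2-dihydronaphthalen-3-yl]methanol
Conditions: i-Bu2AlH, CH2Cl2, −78 °C; then aq. potassium sodium tartrate (KNaC4H4O6)
Reagents that add atoms: none
Why: 1,2-Reduction of the conjugated ester by i-Bu2AlH to the allylic alcohol; silyl and benzyl ethers are inert, and any isopropyl ester formed by exchange in step 6 would converge to the same alcohol.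

Step 9
Reactants: 14 [(1S,2R)-7-(benzyloxy)-1-[4-(benzyloxy)-3-methoxyphenyl]-2-{[(tert-butyldimethylsilyl)oxy]methyl}-6-methoxy-1,2-dihydronaphthalen-3-yl]methanol
Product: 15 (1S,2R)-7-(benzyloxy)-1-[4-(benzyloxy)-3-methoxyphenyl]-2-{[(tert-butyldimethylsilyl)oxy]methyl}-6-methoxy-1,2-dihydronaphthalene-3-carbaldehyde
Conditions: MnO2, CH2Cl2, rt
Reagents that add atoms: none
Why: Heterogeneous MnO2 oxidation, selective for allylic alcohols and stopping at the aldehyde; the product is a push–pull enal conjugated through C4 with ring A.

Step 10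
Reactants: 15 (1S,2R)-7-(benzyloxy)-1-[4-(benzyloxy)-3-methoxyphenyl]-2-{[(tert-butyldimethylsilyl)oxy]methyl}-6-methoxy-1,2-dihydronaphthalene-3-carbaldehyde
Product: 16 (1S,2R)-7-(benzyloxy)-1-[4-(benzyloxy)-3-methoxyphenyl]-2-(hydroxymethyl)-6-methoxy-1,2-dihydronaphthalene-3-carbaldehyde
Conditions: HF·pyridine, pyridine, THF, 0 °C to rt
Reagents that add atoms: none
Why: Fluoride cleavage of the primary silyl ether under buffered, non-basic conditions; the hydroxy enal is expected to stay open-chain, since closure to the lactol would break the conjugation of the enal with ring A and its C7 oxygen.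

Step 11
Reactants: 16 (1S,2R)-7-(benzyloxy)-1-[4-(benzyloxy)-3-methoxyphenyl]-2-(hydroxymethyl)-6-methoxy-1,2-dihydronaphthalene-3-carbaldehyde
Product: 17 [(1S,2R)-7-(benzyloxy)-1-[4-(benzyloxy)-3-methoxyphenyl]-3-formyl-6-methoxy-1,2-dihydronaphthalen-2-yl]methyl acetate
Conditions: Ac2O, pyridine, DMAP (cat.), CH2Cl2, 0 °C
Reagents that add atoms: acetic anhydride, CC(=O)OC(C)=O
Why: DMAP-catalysed acylation of the only free hydroxyl; both phenols are still benzylated, so no selectivity is required.

Step 12
Reactants: 17 [(1S,2R)-7-(benzyloxy)-1-[4-(benzyloxy)-3-methoxyphenyl]-3-formyl-6-methoxy-1,2-dihydronaphthalen-2-yl]methyl acetate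
Product: 18 [(1S,2R)-3-formyl-7-hydroxy-1-(4-hydroxy-3-methoxyphenyl)-6-methoxy-1,2-dihydronaphthalen-2-yl]methyl acetate
Conditions: BCl3, pentamethylbenzene, CH2Cl2, −78 °C; then MeOH
Reagents that add atoms: none
Why: Lewis-acid debenzylation of aryl benzyl ethers with a cation scavenger: BCl3 activates the ether oxygen and the benzyl cation is taken up by pentamethylbenzene in a Friedel–Crafts alkylation. No reductant is involved, so the alkene and aldehyde are not at risk, and the acetate and methyl ethers should be stable at −78 °C.

## Compound list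

1 | 6-bromovanillin (2-bromo-4-hydroxy-5-methoxybenzaldehyde) | O=Cc1cc(OC)c(O)cc1Br | starting material
2 | 4-(benzyloxy)-2-bromo-5-methoxybenzaldehyde | O=Cc1cc(OC)c(OCc2ccccc2)cc1Br | intermediate
3 | [4-(benzyloxy)-3-methoxyphenyl]methanol | OCc1ccc(OCc2ccccc2)c(OC)c1 | starting material
4 | 1-(benzyloxy)-4-(chloromethyl)-2-methoxybenzene | ClCc1ccc(OCc2ccccc2)c(OC)c1 | intermediate
5 | 2-[4-(benzyloxy)-3-methoxybenzyl]-4,4,5,5-tetramethyl-1,3,2-dioxaborolane | CC1(C)OB(Cc2ccc(OCc3ccccc3)c(OC)c2)OC1(C)C | intermediate
6 | 4-(benzyloxy)-2-[4-(benzyloxy)-3-methoxybenzyl]-5-methoxybenzaldehyde | O=Cc1cc(OC)c(OCc2ccccc2)cc1Cc1ccc(OCc2ccccc2)c(OC)c1 | intermediate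
7 | (tert-butyldimethylsilyloxy)acetaldehyde | O=CCO[Si](C)(C)C(C)(C)C | starting material
8 | methyl (triphenylphosphoranylidene)acetate | COC(=O)C=P(c1ccccc1)(c1ccccc1)c1ccccc1 | starting material
9 | methyl (E)-4-[(tert-butyldimethylsilyl)oxy]but-2-enoate | COC(=O)/C=C/CO[Si](C)(C)C(C)(C)C | intermediate
10 | (E,E)-hydroxy-o-quinodimethane (photoenol of 6, hydroxyl and aryl outward; held on titanium) | O/C=C1\C=C(OC)C(OCc2ccccc2)=C\C1=C/c1ccc(OCc2ccccc2)c(OC)c1 | intermediate (not isolated)
11 | methyl (1S,2R,3S,4S)-7-(benzyloxy)-1-[4-(benzyloxy)-3-methoxyphenyl]-2-{[(tert-butyldimethylsilyl)oxy]methyl}-4-hydroxy-6-methoxy-1,2,3,4-tetrahydronaphthalene-3-carboxylate (1,2-trans; 2,3-trans; 3,4-cis) | COc1cc([C@H]2c3cc(OCc4ccccc4)c(OC)cc3[C@@H](O)[C@@H](C(=O)OC)[C@@H]2CO[Si](C)(C)C(C)(C)C)ccc1OCc1ccccc1 | intermediate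
12 | C4 methanesulfonate of 11 | COc1cc([C@H]2c3cc(OCc4ccccc4)c(OC)cc3[C@@H](OS(C)(=O)=O)[C@@H](C(=O)OC)[C@@H]2CO[Si](C)(C)C(C)(C)C)ccc1OCc1ccccc1 | intermediate (not isolated)
13 | methyl (1S,2R)-7-(benzyloxy)-1-[4-(benzyloxy)-3-methoxyphenyl]-2-{[(tert-butyldimethylsilyl)oxy]methyl}-6-methoxy-1,2-dihydronaphthalene-3-carboxylate | COc1cc([C@H]2c3cc(OCc4ccccc4)c(OC)cc3C=C(C(=O)OC)[C@@H]2CO[Si](C)(C)C(C)(C)C)ccc1OCc1ccccc1 | intermediate
14 | [(1S,2R)-7-(benzyloxy)-1-[4-(benzyloxy)-3-methoxyphenyl]-2-{[(tert-butyldimethylsilyl)oxy]methyl}-6-methoxy-1,2-dihydronaphthalen-3-yl]methanol | COc1cc([C@H]2c3cc(OCc4ccccc4)c(OC)cc3C=C(CO)[C@@H]2CO[Si](C)(C)C(C)(C)C)ccc1OCc1ccccc1 | intermediate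
15 | (1S,2R)-7-(benzyloxy)-1-[4-(benzyloxy)-3-methoxyphenyl]-2-{[(tert-butyldimethylsilyl)oxy]methyl}-6-methoxy-1,2-dihydronaphthalene-3-carbaldehyde | COc1cc([C@H]2c3cc(OCc4ccccc4)c(OC)cc3C=C(C=O)[C@@H]2CO[Si](C)(C)C(C)(C)C)ccc1OCc1ccccc1 | intermediate
16 | (1S,2R)-7-(benzyloxy)-1-[4-(benzyloxy)-3-methoxyphenyl]-2-(hydroxymethyl)-6-methoxy-1,2-dihydronaphthalene-3-carbaldehyde | COc1cc([C@H]2c3cc(OCc4ccccc4)c(OC)cc3C=C(C=O)[C@@H]2CO)ccc1OCc1ccccc1 | intermediate
17 | [(1S,2R)-7-(benzyloxy)-1-[4-(benzyloxy)-3-methoxyphenyl]-3-formyl-6-methoxy-1,2-dihydronaphthalen-2-yl]methyl acetate | COc1cc([C@H]2c3cc(OCc4ccccc4)c(OC)cc3C=C(C=O)[C@@H]2COC(C)=O)ccc1OCc1ccccc1 | intermediate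
18 | [(1S,2R)-3-formyl-7-hydroxy-1-(4-hydroxy-3-methoxyphenyl)-6-methoxy-1,2-dihydronaphthalen-2-yl]methyl acetate | COc1cc([C@H]2c3cc(O)c(OC)cc3C=C(C=O)[C@@H]2COC(C)=O)ccc1O | target

## Step count and least certain steps

Total: 12 steps. Longest linear sequence: 10 steps (3 to 18 through steps 2, 3, 4, 6, 7, 8, 9, 10, 11, 12).

**Step 6 (key step).**
- *Most likely failure:* poor discrimination between the two faces of the dienolate. An acyclic enoate binds titanium through one carbonyl and can rotate about its C–C(O) bond, so the chiral diol may transmit little bias.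
- *Secondary threats:* triplet-sensitised E/Z isomerisation of 9 by the excited aldehyde, which would erode the alkene geometry, and return of the dienol to 6 before the β-substituted enoate captures it.
- *Fallback:* setting out from 6 and 9, the cycloaddition is run with Ti(OiPr)4 alone. This keeps regio- and endo control but gives 11 as the racemate, that is together with its enantiomer methyl (1R,2S,3R,4R)-7-(benzyloxy)-1-[4-(benzyloxy)-3-methoxyphenyl]-2-{[(tert-butyldimethylsilyl)oxy]methyl}-4-hydroxy-6-methoxy-1,2,3,4-tetrahydronaphthalene-3-carboxylate F1. Acylation of the C4 hydroxyl of the mixture with (1S)-camphanoyl chloride (Et3N, DMAP, CH2Cl2) turns 11 into methyl (1S,2R,3S,4S)-7-(benzyloxy)-1-[4-(benzyloxy)-3-methoxyphenyl]-2-{[(tert-butyldimethylsilyl)oxy]methyl}-4-[(1S,4R)-camphanoyloxy]-6-methoxy-1,2,3,4-tetrahydronaphthalene-3-carboxylate F2 and turns F1 into methyl (1R,2S,3R,4R)-7-(benzyloxy)-1-[4-(benzyloxy)-3-methoxyphenyl]-2-{[(tert-butyldimethylsilyl)oxy]methyl}-4-[(1S,4R)-camphanoyloxy]-6-methoxy-1,2,3,4-tetrahydronaphthalene-3-carboxylate F3. The diastereomers F2 and F3 are separated by chromatography or crystallisation, and the camphanoyl unit serves as internal reference for assigning configuration by X-ray diffraction. F3 is set aside. DBU then eliminates camphanic acid from F2 by an E1cB pathway, with the same anti C3–H/C4–O arrangement as in step 7, and the route is rejoined at 13. The resolving group is thus lost in a step the route needs anyway.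

**Step 12.**
- *Most likely failure:* attack of the Lewis acid on the primary acetate (loss of the acetyl group) or on the enal during the time needed to cleave two benzyl ethers, leading to incomplete or unselective deprotection.
- *Fallback:* setting out from 16, the benzyl ethers are removed before the acetate exists (BCl3, pentamethylbenzene, CH2Cl2, −78 °C) to give (1S,2R)-7-hydroxy-1-(4-hydroxy-3-methoxyphenyl)-2-(hydroxymethyl)-6-methoxy-1,2-dihydronaphthalene-3-carbaldehyde F4. The primary alcohol of F4 is then acetylated in the presence of the two phenols with immobilised Candida antarctica lipase B and vinyl acetate in THF. This lipase-type acylation distinguishes aliphatic from phenolic hydroxyl groups, and the route is rejoined at 18.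

**Step 9.**
- *Most likely failure:* dehydrogenation of the electron-rich 1-aryl-1,2-dihydronaphthalene to the arylnaphthalene on the oxidant surface, which would erase both stereocentres.
- *Fallback:* setting out from 13, the aldehyde is reached by reduction only. Aminolysis with MeNH(OMe)·HCl and i-PrMgCl (THF, −20 to 0 °C) gives the Weinreb amide (1S,2R)-7-(benzyloxy)-1-[4-(benzyloxy)-3-methoxyphenyl]-2-{[(tert-butyldimethylsilyl)oxy]methyl}-N,6-dimethoxy-N-methyl-1,2-dihydronaphthalene-3-carboxamide F5. Reduction of F5 with i-Bu2AlH (THF, −78 °C) stops at the aldehyde because of the chelated tetrahedral intermediate, and the route is rejoined at 15 without passing through 14 or any oxidant.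

**Step 4.**
- *Most likely failure:* protodeboronation or homocoupling of the benzylic boronate outrunning the slow transmetalation of an sp3 boron reagent.
- *Fallback:* setting out from 2, the roles of the partners are exchanged. Miyaura borylation (B2pin2, PdCl2(dppf), KOAc, dioxane, 85 °C) gives 4-(benzyloxy)-5-methoxy-2-(4,4,5,5-tetramethyl-1,3,2-dioxaborolan-2-yl)benzaldehyde F6, whose sp2 boron transmetalates readily. Coupling of F6 with benzylic chloride 4 (Pd(PPh3)4, K3PO4, PhMe with a little water, 80 °C) rejoins the route at 6.

## Further compounds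

F1 | step 6 | methyl (1R,2S,3R,4R)-7-(benzyloxy)-1-[4-(benzyloxy)-3-methoxyphenyl]-2-{[(tert-butyldimethylsilyl)oxy]methyl}-4-hydroxy-6-methoxy-1,2,3,4-tetrahydronaphthalene-3-carboxylate (enantiomer of 11) | COc1cc([C@@H]2c3cc(OCc4ccccc4)c(OC)cc3[C@H](O)[C@H](C(=O)OC)[C@H]2CO[Si](C)(C)C(C)(C)C)ccc1OCc1ccccc1
F2 | step 6 | methyl (1S,2R,3S,4S)-7-(benzyloxy)-1-[4-(benzyloxy)-3-methoxyphenyl]-2-{[(tert-butyldimethylsilyl)oxy]methyl}-4-[(1S,4R)-camphanoyloxy]-6-methoxy-1,2,3,4-tetrahydronaphthalene-3-carboxylate (C4 camphanate of 11) | COc1cc([C@H]2c3cc(OCc4ccccc4)c(OC)cc3[C@@H](OC(=O)[C@@]56CC[C@@](C)(C(=O)O5)C6(C)C)[C@@H](C(=O)OC)[C@@H]2CO[Si](C)(C)C(C)(C)C)ccc1OCc1ccccc1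
F3 | step 6 | methyl (1R,2S,3R,4R)-7-(benzyloxy)-1-[4-(benzyloxy)-3-methoxyphenyl]-2-{[(tert-butyldimethylsilyl)oxy]methyl}-4-[(1S,4R)-camphanoyloxy]-6-methoxy-1,2,3,4-tetrahydronaphthalene-3-carboxylate (C4 camphanate of F1) | COc1cc([C@@H]2c3cc(OCc4ccccc4)c(OC)cc3[C@H](OC(=O)[C@@]56CC[C@@](C)(C(=O)O5)C6(C)C)[C@H](C(=O)OC)[C@H]2CO[Si](C)(C)C(C)(C)C)ccc1OCc1ccccc1
F4 | step 12 | (1S,2R)-7-hydroxy-1-(4-hydroxy-3-methoxyphenyl)-2-(hydroxymethyl)-6-methoxy-1,2-dihydronaphthalene-3-carbaldehyde | COc1cc([C@H]2c3cc(O)c(OC)cc3C=C(C=O)[C@@H]2CO)ccc1O
F5 | step 9 | (1S,2R)-7-(benzyloxy)-1-[4-(benzyloxy)-3-methoxyphenyl]-2-{[(tert-butyldimethylsilyl)oxy]methyl}-N,6-dimethoxy-N-methyl-1,2-dihydronaphthalene-3-carboxamide | COc1cc([C@H]2c3cc(OCc4ccccc4)c(OC)cc3C=C(C(=O)N(C)OC)[C@@H]2CO[Si](C)(C)C(C)(C)C)ccc1OCc1ccccc1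
F6 | step 4 | 4-(benzyloxy)-5-methoxy-2-(4,4,5,5-tetramethyl-1,3,2-dioxaborolan-2-yl)benzaldehyde | O=Cc1cc(OC)c(OCc2ccccc2)cc1B1OC(C)(C)C(C)(C)O1
A1 | alternative 1 | (3aR,4S)-6-(benzyloxy)-4-[4-(benzyloxy)-3-methoxyphenyl]-7-methoxy-1,3,3a,4-tetrahydronaphtho[2,3-c]furan (3a,4-trans) | COc1cc([C@H]2c3cc(OCc4ccccc4)c(OC)cc3C=C3COC[C@H]23)ccc1OCc1ccccc1
A2 | alternative 1 | 1-(benzyloxy)-4-[(E)-3-({3-[4-(benzyloxy)-3-methoxyphenyl]prop-2-yn-1-yl}oxy)prop-1-en-1-yl]-2-methoxybenzene | COc1cc(C#CCOC/C=C/c2ccc(OCc3ccccc3)c(OC)c2)ccc1OCc1ccccc1
A3 | alternative 2 | [(1S,2S)-7-(benzyloxy)-1-[4-(benzyloxy)-3-methoxyphenyl]-6-methoxy-4-oxo-1,2,3,4-tetrahydronaphthalen-2-yl]methyl acetate (1,2-trans) | COc1cc([C@H]2c3cc(OCc4ccccc4)c(OC)cc3C(=O)C[C@@H]2COC(C)=O)ccc1OCc1ccccc1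
A4 | alternative 2 | {2-[4-(benzyloxy)-3-methoxybenzoyl]-3-[4-(benzyloxy)-3-methoxyphenyl]cyclopropyl}methyl acetate, configured at the acetoxymethyl-bearing carbon (the only ring centre that survives the key step) | COc1cc(C(=O)C2[C@H](COC(C)=O)C2c2ccc(OCc3ccccc3)c(OC)c2)ccc1OCc1ccccc1
A5 | alternative 3 | methyl 7-(benzyloxy)-1-[4-(benzyloxy)-3-methoxyphenyl]-6-methoxy-4-oxo-2-vinyl-1,2,3,4-tetrahydronaphthalene-3-carboxylate (1,2-trans, 2,3-trans; C1 and C2 configured as in 18) | COc1cc([C@H]2c3cc(OCc4ccccc4)c(OC)cc3C(=O)[C@@H](C(=O)OC)[C@@H]2C=C)ccc1OCc1ccccc1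
A6 | alternative 3 | methyl 3-{4-(benzyloxy)-2-[(1S,2E)-1-[4-(benzyloxy)-3-methoxyphenyl]-4-[(methoxycarbonyl)oxy]but-2-en-1-yl]-5-methoxyphenyl}-3-oxopropanoate | COC(=O)CC(=O)c1cc(OC)c(OCc2ccccc2)cc1[C@@H](/C=C/COC(=O)OC)c1ccc(OCc2ccccc2)c(OC)c1
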